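## Retrosynthetic overview

1. Ring C is cut at the O1–C2 bond of the (2S)-flavanone. This gives an unprotected (E)-2,2',4'-trihydroxychalcone, and the forward step is an enantioselective cycloisomerisation that sets C2.
2. The chalcone C=C bond is cut (Claisen–Schmidt) into 3-prenylresacetophenone and 7-hydroxy-2,2-dimethylchromene-6-carbaldehyde.
3. The ketone comes from resacetophenone and prenyl bromide by C-prenylation at C3.
4. The aldehyde comes from ortho-formylation of 2,2-dimethylchromen-7-ol, which is made from resorcinol and prenal.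
5. Ring order: benzene rings A and B are bought, the pyran ring of the chromene is made first, and ring C is made last. No protecting groups are used.

Assumption: the sense of induction of the new step cannot be known beforehand. The (R)-acid is written for the 2S product; if the first run gives 2R, the equally available (S)-acid is used with nothing else changed.

## Route

Step 1
Reactants: 1 2,4-dihydroxyacetophenone; 2 prenyl bromide (1-bromo-3-methylbut-2-ene)
Product: 3 1-[2,4-dihydroxy-3-(3-methylbut-2-en-1-yl)phenyl]ethan-1-one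
Conditions: KOH (1.1 equiv), H2O, 0 °C to rt, 16 h; then 1 M HCl; chromatography
Reagents that add atoms: 2 prenyl bromide, CC(C)=CCBr
Why: Nuclear C-prenylation (SN2) of the ambident resorcinol-type phenolate: water solvates the oxygen, so the allylic bromide is attacked by C3, the carbon activated by both oxygens, and the minor 5-C- and 4-O-prenyl isomers are removed by chromatography (about 30–35 % of 3 is normal).

Step 2
Reactants: 4 resorcinol; 5 3-methylbut-2-enal (prenal)
Product: 7 2,2-dimethyl-2H-chromen-7-ol, via ortho-quinone methide 6 (not isolated)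
Conditions: 4 (1.5 equiv), ethylenediammonium diacetate (10 mol %), xylene, reflux, 10 h
Reagents that add atoms: 5 3-methylbut-2-enal, CC(C)=CC=O
Why: Knoevenagel-type condensation of the prenal iminium ion at C4 of resorcinol (para to one OH and least hindered) gives 6, which closes by oxa-6π electrocyclisation (formal [3+3] chromene annulation), and excess resorcinol suppresses a second annulation.

Step 3
Reactants: 7 2,2-dimethyl-2H-chromen-7-ol; 8 formaldehyde (charged as paraformaldehyde)
Product: 10 7-hydroxy-2,2-dimethyl-2H-chromene-6-carbaldehyde, via hydroxymethyl phenol 9 (not isolated)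
Conditions: MgCl2 (2 equiv), Et3N (4 equiv), (CH2O)n (6 equiv), MeCN, reflux, 4 h; then cold 1 M HCl
Reagents that add atoms: 8 formaldehyde (as paraformaldehyde), C=O
Why: Casnati–Skattebøl ortho-formylation: the magnesium phenolate delivers formaldehyde only ortho to the OH, at the open C6 rather than the crowded C8 between two oxygens, and a second formaldehyde oxidises the benzylic alkoxide of 9 by Oppenauer-type hydride transfer.

Step 4
Reactants: 3 1-[2,4-dihydroxy-3-(3-methylbut-2-en-1-yl)phenyl]ethan-1-one; 10 7-hydroxy-2,2-dimethyl-2H-chromene-6-carbaldehyde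
Product: 12 (E)-1-[2,4-dihydroxy-3-(3-methylbut-2-en-1-yl)phenyl]-3-(7-hydroxy-2,2-dimethyl-2H-chromen-6-yl)prop-2-en-1-one, via aldol adduct 11 (not isolated)
Conditions: KOH (50 % aq, 20 equiv), EtOH, argon, dark, rt to 45 °C, 48–72 h; then cold 1 M HCl to pH 5–6; crystallisation
Reagents that add atoms: none
Why: Claisen–Schmidt aldol condensation with E1cB dehydration of 11, as used for unprotected polyhydroxychalcones: the conjugated (E)-chalcone triphenolate is the thermodynamic sink, strong base keeps ring C open so no racemic flavanone is carried on, and prenyl and chromene are inert to base.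

Step 5
Reactants: 12 (E)-1-[2,4-dihydroxy-3-(3-methylbut-2-en-1-yl)phenyl]-3-(7-hydroxy-2,2-dimethyl-2H-chromen-6-yl)prop-2-en-1-one
Product: 14 (2S)-7-hydroxy-2-(7-hydroxy-2,2-dimethyl-2H-chromen-6-yl)-8-(3-methylbut-2-en-1-yl)-2,3-dihydro-4H-chromen-4-one, via keto ortho-quinone methide 13 (not isolated)
Conditions: (R)-3,3'-bis(2,4,6-triisopropylphenyl)-1,1'-binaphthyl-2,2'-diyl hydrogen phosphate (10 mol %), toluene/CH2Cl2 4:1 (0.02 M, not dried), 35 °C, dark, stopped at about 85 % conversion; silica plug (recovered 12 recycled); recrystallisation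
Reagents that add atoms: none
Why: Proposed new method: a chiral phosphoric acid has not been used to cycloisomerise a 2,2'-dihydroxychalcone. The free ortho-OH and para-oxygen of ring B make the chalcone an acyl-substituted ortho-hydroxystyrene, so the acid can put its proton on C-alpha (the electron-rich end of this push–pull alkene) while P=O takes the ring B phenol proton, giving 13. In 13 the quinone-methide oxygen is held by P–OH and P=O accepts the proton of the attacking 2'-OH, so the O1–C2 bond forms as a 6-exo-trig oxa-conjugate addition inside the 2,4,6-triisopropylphenyl pocket on the Si face of C-beta (this gives 2S), and ring B re-aromatises directly to 14. The weak acid leaves prenyl and chromene untouched, and the free phenols do not poison it as they would an amine base. Undried apolar solvent and darkness hold back the Z-chalcone/flavylium side equilibrium, and the run is stopped before the slow 2R channel can erode ee. The closest known reaction types are phosphoric-acid-catalysed enantioselective conjugate additions to ortho-quinone methides made in situ from ortho-hydroxystyrenes or ortho-hydroxybenzyl alcohols, and the poorly selective acid- or cinchona-base-catalysed chalcone–flavanone isomerisation.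

## Compound list

| No. | Name | SMILES | Role |
|---|---|---|---|
| 1 | 2,4-dihydroxyacetophenone | CC(=O)c1ccc(O)cc1O | starting material |
| 2 | prenyl bromide (1-bromo-3-methylbut-2-ene) | CC(C)=CCBr | starting material |
| 3 | 1-[2,4-dihydroxy-3-(3-methylbut-2-en-1-yl)phenyl]ethan-1-one | CC(C)=CCc1c(O)ccc(C(C)=O)c1O | intermediate |
| 4 | resorcinol | Oc1cccc(O)c1 | starting material |
| 5 | 3-methylbut-2-enal | CC(C)=CC=O | starting material |
| 6 | 3-hydroxy-6-(3-methylbut-2-en-1-ylidene)cyclohexa-2,4-dien-1-one (ortho-quinone methide, not isolated) | O=C1C=C(O)C=CC1=CC=C(C)C | intermediate |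
| 7 | 2,2-dimethyl-2H-chromen-7-ol | CC1(C)C=Cc2ccc(O)cc2O1 | intermediate |
| 8 | formaldehyde (charged as paraformaldehyde) | C=O | starting material |
| 9 | 6-(hydroxymethyl)-2,2-dimethyl-2H-chromen-7-ol (present as magnesium salt, not isolated) | CC1(C)C=Cc2cc(CO)c(O)cc2O1 | intermediate |
| 10 | 7-hydroxy-2,2-dimethyl-2H-chromene-6-carbaldehyde | CC1(C)C=Cc2cc(C=O)c(O)cc2O1 | intermediate |
| 11 | 1-[2,4-dihydroxy-3-(3-methylbut-2-en-1-yl)phenyl]-3-hydroxy-3-(7-hydroxy-2,2-dimethyl-2H-chromen-6-yl)propan-1-one (racemic aldol adduct, not isolated) | CC(C)=CCc1c(O)ccc(C(=O)CC(O)c2cc3c(cc2O)OC(C)(C)C=C3)c1O | intermediate |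
| 12 | (E)-1-[2,4-dihydroxy-3-(3-methylbut-2-en-1-yl)phenyl]-3-(7-hydroxy-2,2-dimethyl-2H-chromen-6-yl)prop-2-en-1-one | CC(C)=CCc1c(O)ccc(C(=O)/C=C/c2cc3c(cc2O)OC(C)(C)C=C3)c1O | intermediate |
| 13 | 6-{3-[2,4-dihydroxy-3-(3-methylbut-2-en-1-yl)phenyl]-3-oxopropylidene}-2,2-dimethyl-2H-chromen-7(6H)-one (keto ortho-quinone methide, not isolated) | CC(C)=CCc1c(O)ccc(C(=O)CC=C2C=C3C=CC(C)(C)OC3=CC2=O)c1O | intermediate |
| 14 | (2S)-7-hydroxy-2-(7-hydroxy-2,2-dimethyl-2H-chromen-6-yl)-8-(3-methylbut-2-en-1-yl)-2,3-dihydro-4H-chromen-4-one | CC(C)=CCc1c(O)ccc2c1O[C@H](c1cc3c(cc1O)OC(C)(C)C=C3)CC2=O | target |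

## Step count and risks

Total step count: 5.
Longest linear sequence: 4 steps (4 → 7 → 10 → 12 → 14).

**Step 5 (the proposed new step).**
- It can fail in three ways. Protonation of the acyl-bearing alkene carbon by a weak acid may be too slow. Part of the material may rest as Z-chalcone, hemiketal or flavylium phosphate. Reversible closure may erode ee.
- The fallback sets out from 12 and comes back at 14, and uses only known chemistry.
- 12 is cyclised under thermodynamic control with NaOAc in refluxing EtOH to the racemic flavanone F1.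
- F1 is resolved by preparative chromatography on an amylose tris(3,5-dimethylphenylcarbamate) phase into 14 and the (2R)-enantiomer F2.
- F2 is put back into the NaOAc conditions, where it re-equilibrates to F1 and is recycled.

**Step 4.**
- Three phenolates deactivate both the enolate precursor and the aldehyde, so conversion may stay low.
- The fallback sets out from 3 and 10 and comes back at 12, replacing the polyanion condensation by a masked-phenol strategy.
- 3 reacts with MOMCl (1.1 equiv) and K2CO3 in acetone at rt to give the 4-O-MOM ketone F3. The chelated 2-OH stays free.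
- 10 reacts with MOMCl and K2CO3 in refluxing acetone to give the MOM-protected aldehyde F4.
- KOH in EtOH at rt condenses F3 and F4 to the bis-MOM chalcone F5.
- 3 M HCl in MeOH at 45 °C, quenched to pH 5–6 as soon as cleavage is complete, gives 12.

**Step 1.**
- C- versus O-alkylation and C3 versus C5 selectivity are only modest, so the yield may be too low on scale.
- The fallback sets out from 1 and comes back at 3, replacing direct alkylation by an O-to-C transfer.
- 1 is etherified at the free 4-OH with 3-chloro-3-methylbut-1-yne, CuCl2 (1 mol %) and DBU in MeCN at 0 °C to the 1,1-dimethylpropargyl ether F6.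
- Semihydrogenation (H2, Pd/CaCO3 poisoned with Pb(OAc)2, quinoline, EtOAc) gives the 1,1-dimethylallyl ether F7.
- Heating F7 in N,N-diethylaniline at 130 °C triggers an aromatic Claisen rearrangement. The chelated 2-hydroxy ketone directs it to C3, and it delivers 3.

## Further compounds

F1 | step 5 | racemic 7-hydroxy-2-(7-hydroxy-2,2-dimethyl-2H-chromen-6-yl)-8-(3-methylbut-2-en-1-yl)-2,3-dihydro-4H-chromen-4-one | CC(C)=CCc1c(O)ccc2c1OC(c1cc3c(cc1O)OC(C)(C)C=C3)CC2=O
F2 | step 5 | (2R)-7-hydroxy-2-(7-hydroxy-2,2-dimethyl-2H-chromen-6-yl)-8-(3-methylbut-2-en-1-yl)-2,3-dihydro-4H-chromen-4-one | CC(C)=CCc1c(O)ccc2c1O[C@@H](c1cc3c(cc1O)OC(C)(C)C=C3)CC2=O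
F3 | step 4 | 1-[2-hydroxy-4-(methoxymethoxy)-3-(3-methylbut-2-en-1-yl)phenyl]ethan-1-one | CC(C)=CCc1c(OCOC)ccc(C(C)=O)c1O
F4 | step 4 | 7-(methoxymethoxy)-2,2-dimethyl-2H-chromene-6-carbaldehyde | CC1(C)C=Cc2cc(C=O)c(OCOC)cc2O1
F5 | step 4 | (E)-1-[2-hydroxy-4-(methoxymethoxy)-3-(3-methylbut-2-en-1-yl)phenyl]-3-[7-(methoxymethoxy)-2,2-dimethyl-2H-chromen-6-yl]prop-2-en-1-one | CC(C)=CCc1c(OCOC)ccc(C(=O)/C=C/c2cc3c(cc2OCOC)OC(C)(C)C=C3)c1O
F6 | step 1 | 1-{2-hydroxy-4-[(2-methylbut-3-yn-2-yl)oxy]phenyl}ethan-1-one | CC(=O)c1ccc(OC(C)(C)C#C)cc1O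
F7 | step 1 | 1-{2-hydroxy-4-[(2-methylbut-3-en-2-yl)oxy]phenyl}ethan-1-one | CC(=O)c1ccc(OC(C)(C)C=C)cc1O
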